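# Proposed synthesis of (2S)-7-hydroxy-2-[4-methoxy-3,5-bis(3-methylbut-2-enyl)phenyl]chroman-4-one (abyssinone IV 4'-O-methyl ether)

Ar stands throughout for 4-methoxy-3,5-bis(3-methylbut-2-enyl)phenyl. Flavanone numbering (O1, C2, C3, C4, C4a, C5 to C8, C8a; rings A, B and C) is used for all intermediates.

## Analysis of the target

The target is a flavanone. Ring A, a resorcinol-derived benzene with the free phenol at C7, is fused through C4a and C8a to ring C, a dihydropyranone made of O1, C2, C3, C4, C4a and C8a, and ring B sits on C2. C2 is the only stereocentre. It is (S), benzylic, bonded to the ring oxygen and β to the C4 carbonyl, so only absolute control is at stake, but that control must survive every later step. The weak point is this β-aryloxy ketone: enolisation towards C3 expels the O1 phenoxide and opens ring C to the 2'-hydroxychalcone, whose reclosure is not stereoselective, so base is excluded once the ketone is present. The two prenyl groups on ring B, which flank the 4'-methoxy group, are trisubstituted olefins and rule out ozonolysis, hydroboration, hydrogenation and hot strong acid, and the C7 phenol must be masked through the organometallic steps. The difficulty is therefore to set a lone stereocentre by catalysis and then close ring C without base. The route rests on the C3–C4 bond: C4 is a ketone carbon bonded to C4a of ring A, and C3 is an unsubstituted CH2 next to C2. At the enol oxidation level this bond is a C3=C4 double bond inside a cyclic enol ether, which can be drawn from a vinyl group on C2 and a 1-silyloxyvinyl group on C4a; the O1–C2 bond that remains then belongs to a 1-arylallyl aryl ether, the product type of an enantioselective allylic substitution.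

## Retrosynthetic reasoning

**Target 15 back to 13 (through 14).** No skeletal bond is cut. The C4 ketone is written as its tert-butyldimethylsilyl enol ether and the C7 phenol as its methoxymethyl ether. While C4 is an enol ether there is no acidic C3–H next to a carbonyl, so the β-elimination of the O1 phenoxide that would scramble C2 cannot start. The forward step must protonate C3, release silicon from oxygen and solvolyse the acetal with dilute acid; 14 is the ketone passed on the way.

**13 back to 12.** The C3=C4 double bond of the cyclic enol ether is cut by a metathesis transform. This puts a vinyl group on C2 and a 1-silyloxyvinyl group on C4a and returns the two missing CH2 termini. The bond is chosen because C3 is the only ring-C atom with neither a heteroatom nor a substituent, so the cut leaves C2 with all four final substituents in place. Cutting O1–C2 or C2–C3 instead would mean forming a bond at C2 during ring closure, by conjugate addition or aldol chemistry, which is where reversibility threatens the configuration. The gain is a ring closure under neutral conditions that makes or breaks no bond at C2 and delivers C4 at the ketone oxidation level. The forward reaction must engage a hindered, electron-rich 1,1-disubstituted olefin with a ruthenium carbene and leave the two prenyl olefins alone.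

**12 back to 11.** The O–Si bond is cut, which uncovers the methyl ketone. The acetyl group has one enolisable position, so there is no regiochemical question. The forward step must silylate the enolate on oxygen without disturbing the acid-labile acetal or the doubly activated benzylic, allylic ether.

**11 back to 8 and 10.** The O1–C2 bond is cut. C2 in 11 is benzylic and allylic, and an aryl-substituted allyl terminus is the position to which iridium–phosphoramidite catalysts direct heteroatom nucleophiles with branched selectivity and enantiocontrol. The cut makes the only stereocentre the outcome of one catalytic step and splits the molecule into ring-A phenol 10 and ring-B cinnamyl carbonate 8, two fragments of similar size. The forward reaction must form the branched ether on the correct enantioface and be stopped before the catalyst re-ionises the product.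

**8 back to 4 and 5 (through 7 and 6).** The allylic carbonate is traced through allylic alcohol 7 and cinnamate 6 to aldehyde 4, by cutting the C=C bond in an olefination transform with phosphonate 5. This is the standard three-step access to a linear (E)-cinnamyl electrophile; the only requirement is the (E) geometry, which a stabilised phosphonate secures.

**4 back to 2 and 3, and 2 back to 1.** The two aryl–CH2 bonds to the prenyl groups are cut together. They are identical and both ortho to the C4' oxygen, so a twofold cross-coupling of dibromide 2 with allylboronate 3 installs them in one step. They are introduced early so that no cross-coupling is run on a compound that carries the stereocentre. The methyl ether is made first from commercial phenol 1, because the free phenol would interfere with the coupling and with the later steps.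

**10 back to 9.** The acetal C–O bond at the oxygen para to the acetyl group (the later C7 oxygen) is cut. Of the two phenols of 9, the one ortho to the acetyl group is hydrogen-bonded to the carbonyl, so the para hydroxyl is alkylated selectively and the ortho hydroxyl stays free as the nucleophile for the etherification.

## Alternatives that were turned down

**Alternative 1: Aryne insertion into an arylpropiolic acid with oxa-Michael closure.**
- Disconnection: ring C is dismantled at the flavone oxidation level along O1–C8a, C4–C4a and O1–C2. Ring A becomes an aryne, stored as silyl triflate A3, and C2, C3, C4 with ring B become arylpropiolic acid A2.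
- Forward key step: fluoride (CsF) releases the aryne from A3. The carboxylate of A2 adds through oxygen to the aryne carbon remote from bromine, the resulting aryl anion closes onto the acyl carbon, and the four-membered intermediate opens to an ortho-hydroxyaryl ynone. Its phenoxide closes ring C by 6-endo addition to give flavone A1.
- In favour: three bonds and ring C from two fragments of similar size in one operation, without a transition metal. On bonds formed per step it is clearly stronger than the chosen route, whose key step forms one.
- Against: A1 is flat at C2, so the only stereocentre would still have to be made by enantioselective conjugate reduction of a 2-arylchromone. That is a vinylogous ester and a poor acceptor, and the reduction would run in the presence of two prenyl olefins and an aryl bromide. The C5 bromine only steers the regiochemistry of the aryne addition and must be removed again without touching those olefins. Arynes undergo ene reactions with olefins bearing allylic hydrogens, which each prenyl group of A2 offers. A3 needs a multistep preparation of its own.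
- Comparison: this key step does more, but its product is further from the target: one reduction level, one halogen and one stereocentre away. Compound 13 is one acid treatment from 15 with C2 already set.

**Alternative 2: Three-component carbonylative annulation.**
- Disconnection: C4a–C4, C4–C3 and O1–C2, again at the flavone level, leading to iodophenol A5, carbon monoxide and arylacetylene A6.
- Forward key step: zerovalent palladium (from PdCl2(PPh3)2) inserts into the C–I bond of A5, carbon monoxide insertion gives an acylpalladium species, and coupling with A6 gives the ortho-hydroxyaryl ynone. Diethylamine mediates 6-endo closure to flavone A4.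
- In favour: both partners are simple (A6 is one homologation from aldehyde 4), no directing halogen is needed, and the ring system is reached in fewer steps than in the chosen route. On step count to the skeleton this alternative is the stronger one.
- Against: 5-exo closure to the five-membered ring isomer competes with the 6-endo mode and depends delicately on the amine. As in alternative 1, A4 has no stereocentre. The enantioselective 1,4-reduction that must follow has to distinguish the chromone C2=C3 bond from two trisubstituted olefins, stop at the ketone, and be worked up without base, since the product opens by β-elimination. The bulky 3,5-disubstituted ring B at the prochiral carbon makes its selectivity hard to predict.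
- Comparison: in place of the shorter skeleton synthesis, the chosen route sets the stereocentre by a reaction whose selectivity is governed by an aryl-substituted allyl terminus, and nothing afterwards makes or breaks a bond at C2.

**Alternative 3: Aryl ether closure at O1–C8a.**
- Disconnection: the O1–C8a bond is cut, leading to open-chain 1,3-diol A8 with an ortho-bromoaryl group. A8 would come from an enantioselective aldol addition of a brominated ring-A methyl ketone to aldehyde 4, followed by ketone reduction.
- Forward key step: CuI, a phenanthroline ligand and Cs2CO3 convert the C2 hydroxyl into an alkoxide of monovalent copper, which couples with the aryl bromide to form O1–C8a and chromanol A7. The C2–O bond is not broken, so the configuration is retained, and the C4 hydroxyl cannot compete because it would close a four-membered ring.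
- In favour: the ring closure is robust, indifferent to the prenyl groups, and involves no hydrolytically sensitive enol ether. On chemoselectivity towards the prenyl olefins and on reliability of the ring-forming step it is at least as strong as the chosen route and probably stronger.
- Against: the C4 oxidation level takes a detour. The aldol ketone must be reduced so that hot carbonate cannot trigger retro-aldol cleavage or elimination, and A7 must be re-oxidised at the end. The C4 stereocentre of A7 is made only to be destroyed. The stereocentre rests on an enantioselective aldol addition of a methyl ketone, the least dependable class of aldol donors. A brominated ring-A ketone is needed in place of the cheap 9.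
- Comparison: the chosen route offers a constant oxidation level at C4 (ketone, enol ether, ketone), three steps from the stereo-defining event to the target instead of four, and a stereo-defining reaction better matched to an aryl-substituted carbon.

Key step: step 9

Assumption: L* denotes O,O'-(1,1'-binaphthyl-2,2'-diyl) N,N-bis(1-phenylethyl)phosphoramidite. Its (Sa,Sc,Sc) enantiomer is taken to deliver the (S)-ether, following the sense of induction known for aryl-substituted allyl carbonates with heteroatom nucleophiles. If the sense were the reverse, the (Ra,Rc,Rc) antipode would be used and nothing else changes.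

## Route

Step 1
Reactants: 1 3,5-dibromo-4-hydroxybenzaldehyde
Product: 2 3,5-dibromo-4-methoxybenzaldehyde
Conditions: MeI, K2CO3, DMF, 40 °C
Reagents that add atoms: iodomethane, CI
Why: Williamson O-methylation; the phenol flanked by two bromines and para to the formyl group is acidic, and its phenoxide should be alkylated cleanly by the unhindered methyl iodide.

Step 2
Reactants: 2 3,5-dibromo-4-methoxybenzaldehyde; 3 prenylboronic acid pinacol ester (3 equiv)
Product: 4 4-methoxy-3,5-bis(3-methylbut-2-enyl)benzaldehyde (Ar–CHO)
Conditions: PdCl2(dppf) (5 mol %), K3PO4, THF/H2O, 70 °C
Reagents that add atoms: none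
Why: Twofold Suzuki–Miyaura coupling of an allylboronate; after transmetallation the allylpalladium species equilibrates by σ–π–σ interconversion, and reductive elimination from the less hindered primary carbon should give the linear prenyl arene. The aldehyde is inert to zerovalent palladium and to phosphate.

Step 3
Reactants: 4 Ar–CHO; 5 triethyl phosphonoacetate
Product: 6 ethyl (E)-3-Ar-prop-2-enoate
Conditions: NaH, THF, 0 °C to rt
Reagents that add atoms: none
Why: Horner–Wadsworth–Emmons olefination; the stabilised phosphonate anion adds reversibly to the non-enolisable aldehyde and should give the (E)-cinnamate.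

Step 4
Reactants: 6 ethyl (E)-3-Ar-prop-2-enoate
Product: 7 (E)-3-Ar-prop-2-en-1-ol
Conditions: i-Bu2AlH (2.3 equiv), CH2Cl2, −78 °C; aq. potassium sodium tartrate
Reagents that add atoms: none
Why: 1,2-Reduction of an α,β-unsaturated ester to the allylic alcohol by an aluminium hydride at low temperature; the isolated prenyl olefins and the aryl ether are not touched.

Step 5
Reactants: 7 (E)-3-Ar-prop-2-en-1-ol
Product: 8 methyl (E)-3-Ar-prop-2-enyl carbonate
Conditions: ClCO2Me, pyridine, CH2Cl2, 0 °C
Reagents that add atoms: methyl chloroformate, COC(=O)Cl
Why: O-Acylation of a primary allylic alcohol to the carbonate, the leaving group required for ionisation by iridium in step 7.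

Step 6
Reactants: 9 2,4-dihydroxyacetophenone
Product: 10 1-[2-hydroxy-4-(methoxymethoxy)phenyl]ethanone
Conditions: MOMCl (1.1 equiv), K2CO3, acetone, 0 °C to rt
Reagents that add atoms: chloromethyl methyl ether, COCCl
Why: Selective O-alkylation (acetal formation); the 2-hydroxyl is held in a hydrogen bond to the carbonyl and is the less acidic and less nucleophilic one, so the 4-hydroxyl should react alone.

Step 7
Reactants: 8 methyl (E)-3-Ar-prop-2-enyl carbonate; 10 1-[2-hydroxy-4-(methoxymethoxy)phenyl]ethanone (1.5 equiv)
Product: 11 1-[2-{[(1S)-1-Ar-prop-2-enyl]oxy}-4-(methoxymethoxy)phenyl]ethanone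
Conditions: 10, LiN(SiMe3)2, THF, 0 °C; then 8, [Ir(cod)Cl]2 (2 mol %), (Sa,Sc,Sc)-L* (4 mol %, pre-activated with n-PrNH2), THF, 25–50 °C, stopped at full conversion of 8; Et3N-treated silica
Reagents that add atoms: none
Why: Iridium-catalysed asymmetric allylic etherification: the cyclometallated iridium–phosphoramidite complex ionises the carbonate to an allyl complex of trivalent iridium, and the phenoxide attacks the aryl-bearing terminus anti to the metal to give the branched ether. C2 is set here: the ligand antipode fixes which face of the allyl ligand is bound to iridium and thereby the (S) configuration. The lithium phenoxide is formed first so that the phenol oxygen, not the ketone α-carbon, is the nucleophile.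

Step 8
Reactants: 11 1-[2-{[(1S)-1-Ar-prop-2-enyl]oxy}-4-(methoxymethoxy)phenyl]ethanone
Product: 12 tert-butyl{[1-(2-{[(1S)-1-Ar-prop-2-enyl]oxy}-4-(methoxymethoxy)phenyl)ethenyl]oxy}dimethylsilane
Conditions: KN(SiMe3)2, THF, −78 °C; TBSCl, −78 to 0 °C; cold aq. NaHCO3; Et3N-treated silica
Reagents that add atoms: tert-butyldimethylsilyl chloride, CC(C)(C)[Si](C)(C)Cl
Why: Silyl enol ether formation by kinetic deprotonation of the methyl ketone (its only enolisable position) and O-silylation of the potassium enolate. An amide base with the silyl chloride is used instead of a silyl triflate with an amine, because silyl triflates can cleave aryl methoxymethyl ethers and ionise the doubly activated ether at C2. No bond to the stereocentre is touched.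

Step 9
Reactants: 12 tert-butyl{[1-(2-{[(1S)-1-Ar-prop-2-enyl]oxy}-4-(methoxymethoxy)phenyl)ethenyl]oxy}dimethylsilane
Product: 13 (2S)-2-Ar-4-(tert-butyldimethylsilyloxy)-7-(methoxymethoxy)-2H-chromene
Conditions: second-generation Grubbs catalyst RuCl2(=CHPh)(PCy3)(H2IMes) (5–10 mol %), degassed toluene (0.005 M), 60 °C, argon purge, dark; filtration through Et3N-treated silica
Reagents that add atoms: none
Why: Ring-closing olefin metathesis of an acyclic silyl enol ether. The ruthenium benzylidene exchanges first with the only monosubstituted olefin, the vinyl group on C2, to give the alkylidene at the future C3; this adds intramolecularly across the 1-silyloxyvinyl group with ruthenium on the terminal CH2 and the carbene carbon on the oxygen-bearing carbon, and cycloreversion of the ruthenacyclobutane releases the C3=C4 bond and a ruthenium methylidene, which carries the chain with loss of ethene. The closest known reactions are the ring-closing metathesis of ketone-derived silyl enol ethers to five- to seven-membered cyclic enol ethers and the closure of ortho-vinylaryl 1-arylallyl ethers to 2-aryl-2H-chromenes. Ring C, six-membered, is closed as an endocyclic olefin from a 1,7-diene whose two olefins are held ortho to each other on ring A by the aryl ether, so closure is entropically favoured. No stereocentre is formed and no bond to C2 is made or broken, so the (S) configuration from step 7 is carried over. The step needs chemoselectivity for the two terminal olefins over the two prenyl groups: these are trisubstituted and slow to react, and their intramolecular engagement would require a strained meta-bridged cyclophane, while high dilution and removal of ethene suppress intermolecular exchange and methylidene attack on the prenyl groups. The orientation of the metallacycle that closes the ring leaves ruthenium as the methylidene and not as a silyloxy-substituted carbene, which would be a dead end.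

Step 10
Reactants: 13 (2S)-2-Ar-4-(tert-butyldimethylsilyloxy)-7-(methoxymethoxy)-2H-chromene
Product: 15 (2S)-7-hydroxy-2-Ar-chroman-4-one, via MOM-protected flavanone 14 (not isolated)
Conditions: 2 M aq. HCl, THF/MeOH, 0 °C; then 45 °C
Reagents that add atoms: none
Why: Acid hydrolysis of the silyl enol ether (protonation at C3, loss of silicon from the oxocarbenium ion) should give ketone 14 at 0 °C, and warming solvolyses the methoxymethyl acetal. Acid is chosen over fluoride or base because an enolate at C3 would expel the O1 phenoxide and racemise C2, whereas the protonated ketone should not open under these conditions. The prenyl groups have no free phenol beside them, so acid-induced chroman formation is not possible.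

## Compound list

1 | 3,5-dibromo-4-hydroxybenzaldehyde | O=Cc1cc(Br)c(O)c(Br)c1 | starting material
2 | 3,5-dibromo-4-methoxybenzaldehyde | COc1c(Br)cc(C=O)cc1Br | intermediate
3 | prenylboronic acid pinacol ester, 4,4,5,5-tetramethyl-2-(3-methylbut-2-enyl)-1,3,2-dioxaborolane | CC(C)=CCB1OC(C)(C)C(C)(C)O1 | starting material
4 | 4-methoxy-3,5-bis(3-methylbut-2-enyl)benzaldehyde | COc1c(CC=C(C)C)cc(C=O)cc1CC=C(C)C | intermediate
5 | triethyl phosphonoacetate | CCOC(=O)CP(=O)(OCC)OCC | starting material
6 | ethyl (E)-3-[4-methoxy-3,5-bis(3-methylbut-2-enyl)phenyl]prop-2-enoate | CCOC(=O)/C=C/c1cc(CC=C(C)C)c(OC)c(CC=C(C)C)c1 | intermediate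
7 | (E)-3-[4-methoxy-3,5-bis(3-methylbut-2-enyl)phenyl]prop-2-en-1-ol | OC/C=C/c1cc(CC=C(C)C)c(OC)c(CC=C(C)C)c1 | intermediate
8 | methyl (E)-3-[4-methoxy-3,5-bis(3-methylbut-2-enyl)phenyl]prop-2-enyl carbonate | COC(=O)OC/C=C/c1cc(CC=C(C)C)c(OC)c(CC=C(C)C)c1 | intermediate
9 | 2,4-dihydroxyacetophenone | CC(=O)c1ccc(O)cc1O | starting material
10 | 1-[2-hydroxy-4-(methoxymethoxy)phenyl]ethanone | CC(=O)c1ccc(OCOC)cc1O | intermediate
11 | 1-[2-{[(1S)-1-[4-methoxy-3,5-bis(3-methylbut-2-enyl)phenyl]prop-2-enyl]oxy}-4-(methoxymethoxy)phenyl]ethanone | COc1c(CC=C(C)C)cc([C@@H](Oc2cc(OCOC)ccc2C(C)=O)C=C)cc1CC=C(C)C | intermediate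
12 | tert-butyl{[1-(2-{[(1S)-1-[4-methoxy-3,5-bis(3-methylbut-2-enyl)phenyl]prop-2-enyl]oxy}-4-(methoxymethoxy)phenyl)ethenyl]oxy}dimethylsilane | COc1c(CC=C(C)C)cc([C@@H](Oc2cc(OCOC)ccc2C(=C)O[Si](C)(C)C(C)(C)C)C=C)cc1CC=C(C)C | intermediate
13 | (2S)-4-(tert-butyldimethylsilyloxy)-7-(methoxymethoxy)-2-[4-methoxy-3,5-bis(3-methylbut-2-enyl)phenyl]-2H-chromene | COc1c(CC=C(C)C)cc([C@@H]2C=C(O[Si](C)(C)C(C)(C)C)c3ccc(OCOC)cc3O2)cc1CC=C(C)C | intermediate
14 | (2S)-7-(methoxymethoxy)-2-[4-methoxy-3,5-bis(3-methylbut-2-enyl)phenyl]chroman-4-one | COc1c(CC=C(C)C)cc([C@@H]2CC(=O)c3ccc(OCOC)cc3O2)cc1CC=C(C)C | intermediate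
15 | (2S)-7-hydroxy-2-[4-methoxy-3,5-bis(3-methylbut-2-enyl)phenyl]chroman-4-one (abyssinone IV 4'-O-methyl ether) | COc1c(CC=C(C)C)cc([C@@H]2CC(=O)c3ccc(O)cc3O2)cc1CC=C(C)C | target

## Step count and least certain steps

Total: 10 steps. Longest linear sequence: 9 steps (steps 1 to 5 and 7 to 10, from 1). The ring-A branch (steps 6 to 10) is 5 steps.

**Step 9 (key step).** The most likely failures are:
- loss of the silyl group by adventitious acid before ring closure, which returns the unreactive ketone;
- slow engagement of the hindered, electron-rich 1,1-disubstituted olefin, so that intermolecular metathesis and methylidene exchange at the prenyl groups (degradation of prenyl to allyl) compete;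
- double-bond migration of the allylic ether by ruthenium hydrides.

Fallback: ring C would be closed at O1–C2 instead, by catalytic enantioselective oxa-Michael addition, setting out from 10 and 4. C-Acylation of the dianion of 10 (LiN(SiMe3)2, then di-tert-butyl dicarbonate, THF, −78 °C) should give the β-keto ester tert-butyl 3-[2-hydroxy-4-(methoxymethoxy)phenyl]-3-oxopropanoate F1. Knoevenagel condensation of F1 with 4 (piperidine, AcOH, toluene, molecular sieves) should give the alkylidene β-keto ester tert-butyl 2-[2-hydroxy-4-(methoxymethoxy)benzoyl]-3-Ar-prop-2-enoate F2. A cinchona-alkaloid-derived bifunctional thiourea, of the pseudoenantiomeric series that delivers the 2S product, would close ring C by 6-endo addition of the phenol to give tert-butyl (2S)-7-(methoxymethoxy)-2-Ar-4-oxochromane-3-carboxylate F3. p-TsOH in toluene at 80 °C would then remove 2-methylpropene and CO2 to give 14, rejoining the route at the warm stage of step 10. The ester makes the acceptor reactive enough for a hydrogen-bonding catalyst, and decarboxylation under acid avoids base.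

**Step 7.** The acyl-substituted, chelated phenoxide is a weak nucleophile, so substitution may be slow. Because the same phenoxide is a good leaving group, the catalyst may re-ionise the product, eroding enantiomeric purity and causing isomerisation to the linear ether.

Fallback: the C–O bond would be made by Mitsunobu inversion of an enantioenriched allylic alcohol, setting out from 8. Iridium-catalysed substitution of 8 with KOSiEt3 ([Ir(cod)Cl]2, (Ra,Rc,Rc)-L*, CH2Cl2, rt), a strong oxygen nucleophile, should give triethyl{[(1R)-1-Ar-prop-2-enyl]oxy}silane F4. Desilylation (Bu4NF, THF, 0 °C) gives (1R)-1-Ar-prop-2-en-1-ol F5. Mitsunobu coupling of F5 with 10 (PPh3, DIAD, toluene, 0 °C) should give 11 with inversion at C2, and no metal catalyst remains to re-ionise it.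

**Step 2.** Coupling may occur through the γ-carbon of the allylboronate, which gives 1,1-dimethylallyl groups. The boronate may be lost by protodeboronation, and the second coupling next to the methoxy group may be incomplete.

Fallback: the regiochemical question would be removed by coupling an unsubstituted allyl group and building the prenyl terminus afterwards, setting out from 2. Twofold Stille coupling with allyltributylstannane (Pd(PPh3)4, toluene, 100 °C) should give 4-methoxy-3,5-bis(prop-2-enyl)benzaldehyde F6. Cross-metathesis of F6 with excess 2-methyl-2-butene (second-generation Grubbs catalyst RuCl2(=CHPh)(PCy3)(H2IMes), CH2Cl2, 40 °C) gives 4.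

**Step 10.** During the warm acetal cleavage, acid may add across the prenyl olefins, or ring C may open and reclose, with loss of configurational purity at C2.

Fallback: the C7 oxygen would be carried as a silyl ether so that all silicon leaves together under buffered fluoride and no warm acid is needed, setting out from 9. Selective silylation of the 4-hydroxyl (i-Pr3SiCl, imidazole, CH2Cl2) should give 1-[2-hydroxy-4-(triisopropylsilyloxy)phenyl]ethanone F7. Etherification with 8 as in step 7 gives 1-[2-{[(1S)-1-Ar-prop-2-enyl]oxy}-4-(triisopropylsilyloxy)phenyl]ethanone F8. Enol silylation as in step 8 gives tert-butyl{[1-(2-{[(1S)-1-Ar-prop-2-enyl]oxy}-4-(triisopropylsilyloxy)phenyl)ethenyl]oxy}dimethylsilane F9. Ring-closing metathesis as in step 9 gives (2S)-2-Ar-4-(tert-butyldimethylsilyloxy)-7-(triisopropylsilyloxy)-2H-chromene F10. Bu4NF buffered with AcOH (THF, 0 °C) then removes both silyl groups and gives 15 directly; the acetic acid protonates the transient enolate before it can open ring C.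

## Further compounds

F1 | step 9 | tert-butyl 3-[2-hydroxy-4-(methoxymethoxy)phenyl]-3-oxopropanoate | CC(C)(C)OC(=O)CC(=O)c1ccc(OCOC)cc1O
F2 | step 9 | tert-butyl 2-[2-hydroxy-4-(methoxymethoxy)benzoyl]-3-[4-methoxy-3,5-bis(3-methylbut-2-enyl)phenyl]prop-2-enoate (olefin geometry not fixed) | COc1c(CC=C(C)C)cc(C=C(C(=O)OC(C)(C)C)C(=O)c2ccc(OCOC)cc2O)cc1CC=C(C)C
F3 | step 9 | tert-butyl (2S)-7-(methoxymethoxy)-2-[4-methoxy-3,5-bis(3-methylbut-2-enyl)phenyl]-4-oxochromane-3-carboxylate (C3 not fixed) | COc1c(CC=C(C)C)cc([C@@H]2C(C(=O)OC(C)(C)C)C(=O)c3ccc(OCOC)cc3O2)cc1CC=C(C)C
F4 | step 7 | triethyl{[(1R)-1-[4-methoxy-3,5-bis(3-methylbut-2-enyl)phenyl]prop-2-enyl]oxy}silane | COc1c(CC=C(C)C)cc([C@H](O[Si](CC)(CC)CC)C=C)cc1CC=C(C)C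
F5 | step 7 | (1R)-1-[4-methoxy-3,5-bis(3-methylbut-2-enyl)phenyl]prop-2-en-1-ol | COc1c(CC=C(C)C)cc([C@H](O)C=C)cc1CC=C(C)C
F6 | step 2 | 4-methoxy-3,5-bis(prop-2-enyl)benzaldehyde | COc1c(CC=C)cc(C=O)cc1CC=C
F7 | step 10 | 1-[2-hydroxy-4-(triisopropylsilyloxy)phenyl]ethanone | CC(=O)c1ccc(O[Si](C(C)C)(C(C)C)C(C)C)cc1O
F8 | step 10 | 1-[2-{[(1S)-1-[4-methoxy-3,5-bis(3-methylbut-2-enyl)phenyl]prop-2-enyl]oxy}-4-(triisopropylsilyloxy)phenyl]ethanone | COc1c(CC=C(C)C)cc([C@@H](Oc2cc(O[Si](C(C)C)(C(C)C)C(C)C)ccc2C(C)=O)C=C)cc1CC=C(C)C
F9 | step 10 | tert-butyl{[1-(2-{[(1S)-1-[4-methoxy-3,5-bis(3-methylbut-2-enyl)phenyl]prop-2-enyl]oxy}-4-(triisopropylsilyloxy)phenyl)ethenyl]oxy}dimethylsilane | COc1c(CC=C(C)C)cc([C@@H](Oc2cc(O[Si](C(C)C)(C(C)C)C(C)C)ccc2C(=C)O[Si](C)(C)C(C)(C)C)C=C)cc1CC=C(C)C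
F10 | step 10 | (2S)-4-(tert-butyldimethylsilyloxy)-2-[4-methoxy-3,5-bis(3-methylbut-2-enyl)phenyl]-7-(triisopropylsilyloxy)-2H-chromene | COc1c(CC=C(C)C)cc([C@@H]2C=C(O[Si](C)(C)C(C)(C)C)c3ccc(O[Si](C(C)C)(C(C)C)C(C)C)cc3O2)cc1CC=C(C)C
A1 | alternative 1 | 5-bromo-7-(methoxymethoxy)-2-[4-methoxy-3,5-bis(3-methylbut-2-enyl)phenyl]chromen-4-one | O=c1cc(-c2cc(CC=C(C)C)c(OC)c(CC=C(C)C)c2)oc2cc(OCOC)cc(Br)c12
A2 | alternative 1 | 3-[4-methoxy-3,5-bis(3-methylbut-2-enyl)phenyl]prop-2-ynoic acid | COc1c(CC=C(C)C)cc(C#CC(=O)O)cc1CC=C(C)C
A3 | alternative 1 | 3-bromo-5-(methoxymethoxy)-2-(trimethylsilyl)phenyl trifluoromethanesulfonate | COCOc1cc(Br)c([Si](C)(C)C)c(OS(=O)(=O)C(F)(F)F)c1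
A4 | alternative 2 | 7-(methoxymethoxy)-2-[4-methoxy-3,5-bis(3-methylbut-2-enyl)phenyl]chromen-4-one | O=c1cc(-c2cc(CC=C(C)C)c(OC)c(CC=C(C)C)c2)oc2cc(OCOC)ccc12
A5 | alternative 2 | 2-iodo-5-(methoxymethoxy)phenol | COCOc1ccc(I)c(O)c1
A6 | alternative 2 | 5-ethynyl-2-methoxy-1,3-bis(3-methylbut-2-enyl)benzene | COc1c(CC=C(C)C)cc(C#C)cc1CC=C(C)C
A7 | alternative 3 | (2S,4S)-7-(methoxymethoxy)-2-[4-methoxy-3,5-bis(3-methylbut-2-enyl)phenyl]chroman-4-ol | COc1c(CC=C(C)C)cc([C@@H]2C[C@H](O)c3ccc(OCOC)cc3O2)cc1CC=C(C)C
A8 | alternative 3 | (1S,3S)-1-[2-bromo-4-(methoxymethoxy)phenyl]-3-[4-methoxy-3,5-bis(3-methylbut-2-enyl)phenyl]propane-1,3-diol | COc1c(CC=C(C)C)cc([C@@H](O)C[C@H](O)c2ccc(OCOC)cc2Br)cc1CC=C(C)C
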